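**Strategy.** The cyclopentane ring C (C1', C2', spiro C3', C3a', C9a') is cut at C1'–C9a' and C3'–C3a'. The key step exploits that the benzylic carbon C9' of pyran ring B and the alkene carbon C2 of cyclohexene ring D stand 1,5 across ring C. Written as ketones, they make C3'–C3a' a Michael bond and C1'–C9a' an enolate alkylation bond. In one operation MgI2 opens a menthone-derived spirocyclopropyl ketone (ring D) to a γ-iodo enolate. This adds to C2 of a 3-methylchromone (rings A and B), and the new enolate is alkylated by the iodide, closing ring C and setting C3', C3a' and C9a'. The precursors are a flat chromone and a chiral-pool cyclopropane.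

Key step: step 5

Remark: locants are those of the spiro[cyclohex-2-ene-1,3'-cyclopenta[b]chromene] skeleton (ring A benzene, ring B pyran with O4', ring C cyclopentane, ring D unprimed) and are kept for all intermediates. (−)-Menthone, flopropione and all reagents are taken as commercial. The isomenthone content of commercial menthone concerns a centre (C3 of ring D) that is erased in step 6.

Step 1
Reactants: 1 (−)-menthone, (2S,5R)-5-methyl-2-(propan-2-yl)cyclohexan-1-one
Product: 2 (3R,6S)-3-methyl-2-methylidene-6-(propan-2-yl)cyclohexan-1-one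
Conditions: (CH2O)n, N-methylanilinium trifluoroacetate, THF, reflux
Reagents that add atoms: paraformaldehyde (as formaldehyde), C=O
Why: Mannich-type α-methylenation (Gras conditions): the iminium ion from formaldehyde and the anilinium salt should be attacked by the enol at C6, the only α-carbon with two hydrogens, and loss of N-methylaniline gives the exocyclic enone without touching the C5 methyl stereocentre.

Step 2
Reactants: 2 (3R,6S)-3-methyl-2-methylidene-6-(propan-2-yl)cyclohexan-1-one
Product: 3 (5S,8R)-8-methyl-5-(propan-2-yl)spiro[2.5]octan-4-one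
Conditions: Me3S(O)I, NaH, DMSO, 20 °C
Reagents that add atoms: trimethylsulfoxonium iodide, C[S+](C)(C)=O.[I-]
Why: Corey–Chaykovsky cyclopropanation: dimethylsulfoxonium methylide should add in conjugate fashion to the exocyclic enone and the enolate should displace DMSO in a 3-exo-tet closure; the new spiro carbon carries two identical CH2 arms and is not a stereocentre.

Step 3
Reactants: 4 flopropione, 1-(2,4,6-trihydroxyphenyl)propan-1-one
Product: 5 1-[2,4-bis(benzyloxy)-6-hydroxyphenyl]propan-1-one
Conditions: BnBr (2.1 equiv), K2CO3, acetone, reflux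
Reagents that add atoms: benzyl bromide, BrCc1ccccc1
Why: Williamson ether synthesis: the para hydroxyl and one ortho hydroxyl should be benzylated, whereas the last ortho hydroxyl is held in a hydrogen bond to the ketone and is kept for the ring closure of step 4.

Step 4
Reactants: 5 1-[2,4-bis(benzyloxy)-6-hydroxyphenyl]propan-1-one
Product: 6 5,7-bis(benzyloxy)-3-methyl-4H-chromen-4-one
Conditions: Me2NCH(OMe)2, toluene, 110 °C; then AcOH, 80 °C
Reagents that add atoms: N,N-dimethylformamide dimethyl acetal, COC(OC)N(C)C
Why: Enaminone route to chromones: condensation of the α-CH2 group with the amide acetal gives the α-methyl enaminone, and acid-promoted attack of the free phenol with loss of dimethylamine (addition–elimination) should close the pyranone ring.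

Step 5
Reactants: 3 (5S,8R)-8-methyl-5-(propan-2-yl)spiro[2.5]octan-4-one; 6 5,7-bis(benzyloxy)-3-methyl-4H-chromen-4-one
Product: 9 spiro diketone 6',8'-bis(benzyloxy)-6,9a'-dimethyl-3-(propan-2-yl)spiro[cyclohexane-1,3'-cyclopenta[b]chromane]-2,9'-dione (B/C cis-fused), via γ-iodo magnesium enolate 7 (not isolated), via chromanone magnesium enolate 8 (not isolated)
Conditions: MgI2 (0.3 equiv), THF, 75 °C, sealed tube
Reagents that add atoms: none
Why: Proposed new method: MgI2 is expected to open the ketone-activated cyclopropane of 3 by SN2 attack of iodide at a CH2 carbon to give the γ-iodo magnesium enolate 7, whose enolate carbon adds to C2 of the magnesium-bound chromone 6 (Michael addition) to give the chromanone enolate 8, which closes ring C by C-alkylation at the CH2I carbon and releases MgI2; each elementary step pairs a matched nucleophile and electrophile and only the last one is irreversible. The closest known reaction types are the MgI2-catalysed ring expansion of spirocyclopropyl oxindoles with imines and the Lewis acid–iodide ring-opening aldol reaction of cyclopropyl ketones, here extended to a C=C acceptor as a Michael-initiated ring closure. Ring C closes in the 5-exo-tet mode (enolate C9a' onto C1'), which can only give the cis B/C fusion and so sets C9a' from C3a'. The spiro centre C3' is controlled by the ring D stereocentres: axial attack on the half-chair enolate 7 with methyl and isopropyl groups pseudoequatorial occurs on the face cis to the methyl group, because the chair-like trajectory on the other face requires the ring-flipped form, where the pseudoaxial isopropyl group blocks it. C3a' is set in the reversible Michael step under Curtin–Hammett control, the adduct that turns the CH(CH3) arm of ring D away from the aryloxy oxygen being the one expected to cyclise faster. The step needs attack at C2 instead of C4 of the chromone and C- instead of O-alkylation of 8, which are secured by the soft, hindered character of enolate 7 together with magnesium chelation between the C4 carbonyl and the C5 benzyloxy group, and by the five- versus seven-membered ring size.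

Step 6
Reactants: 9 spiro diketone
Product: 10 enol triflate of 9 at C2=C3 of ring D (9'-ketone unchanged)
Conditions: KN(SiMe3)2, THF, −78 to 0 °C; then PhNTf2, −78 to 20 °C; H2O work-up
Reagents that add atoms: N-phenylbis(trifluoromethanesulfonimide), O=S(=O)(N(c1ccccc1)S(=O)(=O)C(F)(F)F)C(F)(F)F
Why: Enol triflate formation: the only α-hydrogen in 9 is H3 of ring D (the spiro carbon, C9a' and an aryl carbon occupy the other α-positions), so the potassium enolate can form in one direction only and O-sulfonylation by PhNTf2 should give the C2=C3 enol triflate, which also erases the C3 stereocentre.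

Step 7
Reactants: 10 enol triflate
Product: 11 6',8'-bis(benzyloxy)-6,9a'-dimethyl-3-(propan-2-yl)spiro[cyclohex-2-ene-1,3'-cyclopenta[b]chroman]-9'-one
Conditions: Pd(OAc)2 (5 mol %), PPh3, HCO2H, Et3N, DMF, 60 °C
Reagents that add atoms: none
Why: Palladium-catalysed formate reduction of a vinyl triflate (Cacchi reduction): oxidative addition to zerovalent palladium, exchange for formate, loss of CO2 and reductive elimination should replace OTf by H and leave the ring D alkene exactly at C2=C3; the aryl ketone and the benzyl ethers are inert under these conditions.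

Step 8
Reactants: 11 ring D alkene ketone
Product: 12 tertiary alcohol, 9'-(2-methylpropyl)-9'-ol of 11 (OH expected cis to C1'; the epimer serves equally)
Conditions: iBuLi, CeCl3 (iBuCeCl2), THF, −78 °C; then H2O
Reagents that add atoms: isobutyllithium, [Li]CC(C)C
Why: Organocerium 1,2-addition (Imamoto conditions) to a non-enolisable, hindered aryl ketone: the weakly basic reagent iBuCeCl2 should add rather than reduce, from the convex face of the cis-fused B/C system; the configuration of the carbinol carbon is of no consequence because it is planarised in step 9.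

Step 9
Reactants: 12 tertiary alcohol
Product: 14 bis(benzyl ether) of the chromane diol, 6',8'-bis(benzyloxy)-6,9a'-dimethyl-9'-(2-methylpropyl)-3-(propan-2-yl)spiro[cyclohex-2-ene-1,3'-cyclopenta[b]chromane] (configuration as in 16), via benzylic cation 13 (not isolated)
Conditions: Et3SiH, CF3CO2H, CH2Cl2, −40 °C
Reagents that add atoms: none
Why: Ionic hydrogenation (Kursanov–Parnes deoxygenation): acid ionises either carbinol epimer to the same trioxygenated benzylic cation 13, and Et3SiH should deliver hydride to the face of C9' that is anti to the pseudoaxial C1' of ring C, that is syn to the angular methyl group, which places the isobutyl group cis to C1' as in the target; the step is stereoconvergent and the low temperature spares the ring D alkene.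

Step 10
Reactants: 14 bis(benzyl ether)
Product: 15 chromane diol, 6,9a'-dimethyl-9'-(2-methylpropyl)-3-(propan-2-yl)spiro[cyclohex-2-ene-1,3'-cyclopenta[b]chromane]-6',8'-diol
Conditions: BCl3, C6HMe5, CH2Cl2, −78 °C; then H2O
Reagents that add atoms: none
Why: Lewis acid debenzylation with a cation scavenger: BCl3 cleaves the aryl benzyl ethers at low temperature and pentamethylbenzene traps the benzyl cation, so that the acid-sensitive trisubstituted alkene and the chromane ether should survive.

Step 11
Reactants: 15 chromane diol
Product: 16 target, (1R,3a'S,6R,9'S,9a'R)-6',8'-dihydroxy-6,9a'-dimethyl-9'-(2-methylpropyl)-3-(propan-2-yl)spiro[cyclohex-2-ene-1,3'-cyclopenta[b]chromane]-5',7'-dicarbaldehyde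
Conditions: POCl3, DMF, MeCN, 0 to 45 °C; then H2O
Reagents that add atoms: N,N-dimethylformamide, CN(C)C=O; water, O
Why: Vilsmeier–Haack formylation: the two free positions of ring A (C5' and C7') are each ortho or para to three oxygen substituents, so that two successive attacks of the chloroiminium ion followed by hydrolysis should give the dialdehyde, each formyl group being hydrogen-bonded to a neighbouring hydroxyl.

**Compound list**

1 | (−)-menthone, (2S,5R)-5-methyl-2-(propan-2-yl)cyclohexan-1-one | CC(C)[C@@H]1CC[C@@H](C)CC1=O | starting material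
2 | (3R,6S)-3-methyl-2-methylidene-6-(propan-2-yl)cyclohexan-1-one | CC(C)[C@@H]1CC[C@@H](C)C(=C)C1=O | intermediate
3 | (5S,8R)-8-methyl-5-(propan-2-yl)spiro[2.5]octan-4-one | CC(C)[C@@H]1CC[C@@H](C)C2(CC2)C1=O | intermediate
4 | flopropione, 1-(2,4,6-trihydroxyphenyl)propan-1-one | CCC(=O)c1c(O)cc(O)cc1O | starting material
5 | 1-[2,4-bis(benzyloxy)-6-hydroxyphenyl]propan-1-one | CCC(=O)c1c(O)cc(OCc2ccccc2)cc1OCc1ccccc1 | intermediate
6 | 5,7-bis(benzyloxy)-3-methyl-4H-chromen-4-one | CC1=COc2cc(OCc3ccccc3)cc(OCc3ccccc3)c2C1=O | intermediate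
7 | γ-iodo magnesium enolate: iodomagnesium enolate of 2-(2-iodoethyl)-3-methyl-6-(propan-2-yl)cyclohexanone (C1=C2 enolate; CH centres as in 3) | CC(C)[C@@H]1CC[C@@H](C)C(CCI)=C1O[Mg]I | intermediate (not isolated)
8 | chromanone magnesium enolate: C3=C4 iodomagnesium enolate of 5,7-bis(benzyloxy)-2-[1-(2-iodoethyl)-6-methyl-2-oxo-3-(propan-2-yl)cyclohexyl]-3-methylchroman-4-one | CC1=C(O[Mg]I)c2c(OCc3ccccc3)cc(OCc3ccccc3)cc2O[C@@H]1[C@@]1(CCI)C(=O)[C@H](C(C)C)CC[C@H]1C | intermediate (not isolated)
9 | spiro diketone: 6',8'-bis(benzyloxy)-6,9a'-dimethyl-3-(propan-2-yl)spiro[cyclohexane-1,3'-cyclopenta[b]chromane]-2,9'-dione; B/C cis-fused (H3a' and 9a'-CH3 on one face); ring D carbonyl C2 on the face of O4'; 6-CH3 cis and 3-isopropyl trans to C3a' | O=C1c2c(OCc3ccccc3)cc(OCc3ccccc3)cc2O[C@H]2[C@]1(C)CC[C@@]21C(=O)[C@H](C(C)C)CC[C@H]1C | intermediate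
10 | enol triflate: 6',8'-bis(benzyloxy)-6,9a'-dimethyl-9'-oxo-3-(propan-2-yl)spiro[cyclohex-2-ene-1,3'-cyclopenta[b]chroman]-2-yl trifluoromethanesulfonate; other centres as in 9 | O=C1c2c(OCc3ccccc3)cc(OCc3ccccc3)cc2O[C@H]2[C@]1(C)CC[C@@]21C(OS(=O)(=O)C(F)(F)F)=C(C(C)C)CC[C@H]1C | intermediate
11 | 6',8'-bis(benzyloxy)-6,9a'-dimethyl-3-(propan-2-yl)spiro[cyclohex-2-ene-1,3'-cyclopenta[b]chroman]-9'-one; centres as in 9 | O=C1c2c(OCc3ccccc3)cc(OCc3ccccc3)cc2O[C@H]2[C@]1(C)CC[C@@]21C=C(C(C)C)CC[C@H]1C | intermediate
12 | tertiary alcohol: 6',8'-bis(benzyloxy)-6,9a'-dimethyl-9'-(2-methylpropyl)-3-(propan-2-yl)spiro[cyclohex-2-ene-1,3'-cyclopenta[b]chroman]-9'-ol; OH cis to C1' (expected epimer) | CC(C)C[C@@]1(O)c2c(OCc3ccccc3)cc(OCc3ccccc3)cc2O[C@H]2[C@]1(C)CC[C@@]21C=C(C(C)C)CC[C@H]1C | intermediate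
13 | benzylic cation at C9' derived from 12 | CC(C)C[C+]1c2c(OCc3ccccc3)cc(OCc3ccccc3)cc2O[C@H]2[C@]1(C)CC[C@@]21C=C(C(C)C)CC[C@H]1C | intermediate (not isolated)
14 | bis(benzyl ether): 6',8'-bis(benzyloxy)-6,9a'-dimethyl-9'-(2-methylpropyl)-3-(propan-2-yl)spiro[cyclohex-2-ene-1,3'-cyclopenta[b]chromane]; H9' cis to 9a'-CH3, configuration as in 16 | CC(C)C[C@@H]1c2c(OCc3ccccc3)cc(OCc3ccccc3)cc2O[C@H]2[C@]1(C)CC[C@@]21C=C(C(C)C)CC[C@H]1C | intermediate
15 | chromane diol: 6,9a'-dimethyl-9'-(2-methylpropyl)-3-(propan-2-yl)spiro[cyclohex-2-ene-1,3'-cyclopenta[b]chromane]-6',8'-diol; configuration as in 16 | CC(C)C[C@@H]1c2c(O)cc(O)cc2O[C@H]2[C@]1(C)CC[C@@]21C=C(C(C)C)CC[C@H]1C | intermediate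
16 | CNP0121396.3, (1R,3a'S,6R,9'S,9a'R)-6',8'-dihydroxy-6,9a'-dimethyl-9'-(2-methylpropyl)-3-(propan-2-yl)spiro[cyclohex-2-ene-1,3'-cyclopenta[b]chromane]-5',7'-dicarbaldehyde | CC(C)C[C@@H]1c2c(O)c(C=O)c(O)c(C=O)c2O[C@H]2[C@]1(C)CC[C@@]21C=C(C(C)C)CC[C@H]1C | target

**Step count.** Total: 11 steps. Longest linear sequence: 9 steps (4 to 16 through steps 3 to 11, or 1 to 16 through steps 1, 2 and 5 to 11).

**Steps most likely to fail**

Step 5 (proposed new method). The iodo enolate may revert to the cyclopropane faster than it adds to the hindered, electron-rich chromone. The Michael step may also show poor facial selectivity, and iodide may cleave the peri benzyl ether. The fallback uses known chemistry and sets out from 3 and 6. Me3SiI (CH2Cl2, −78 to 0 °C) opens 3 to the γ-iodo trimethylsilyl enol ether F1. Separately, tBuMe2SiOTf converts 6 into the 4-silyloxybenzopyrylium triflate F2. Mukaiyama–Michael addition of F1 to F2 (2,6-lutidine, CH2Cl2, −78 °C) gives the silyl enol ether adduct F3. Bu4NF (THF, −78 to 20 °C) then unveils the chromanone enolate, which closes ring C by intramolecular alkylation and comes back to the route at 9.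

Step 8. Addition may stall, or β-hydride reduction may take over, at the carbonyl group flanked by a quaternary carbon and a peri benzyloxy group. The fallback sets out from 11. The more reactive allylic reagent CH2=C(CH3)CH2MgCl (THF, 0 °C) adds through a six-membered transition state to give the methallyl carbinol F4. Hydrogenation of its 1,1-disubstituted alkene over RhCl(PPh3)3 (H2, benzene) spares the hindered ring D alkene and the benzyl ethers and comes back to the route at 12.

Step 9. Hydride may be delivered to the wrong face of the planar benzylic cation, or the cation may be captured by the ring D alkene. The fallback reverses the order in which hydrogen and carbon are attached to C9' and sets out from 11. LiAlH4 (THF, 0 °C) gives the secondary benzylic alcohol F5. Ionisation with BF3·OEt2 in the presence of trimethyl(2-methylallyl)silane (CH2Cl2, −78 °C, Hosomi–Sakurai-type substitution) then puts the carbon nucleophile on the face that hydride preferred in the failed step, giving the methallyl chromane F6. Hydrogenation over RhCl(PPh3)3 comes back to the route at 14.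

**Further compounds**

F1 | step 5 | γ-iodo trimethylsilyl enol ether, [2-(2-iodoethyl)-3-methyl-6-(propan-2-yl)cyclohex-1-en-1-yl]oxy(trimethyl)silane | CC(C)[C@@H]1CC[C@@H](C)C(CCI)=C1O[Si](C)(C)C
F2 | step 5 | 5,7-bis(benzyloxy)-4-[(tert-butyldimethylsilyl)oxy]-3-methylchromenylium trifluoromethanesulfonate | Cc1c[o+]c2cc(OCc3ccccc3)cc(OCc3ccccc3)c2c1O[Si](C)(C)C(C)(C)C.[O-]S(=O)(=O)C(F)(F)F
F3 | step 5 | silyl enol ether adduct, 5,7-bis(benzyloxy)-4-[(tert-butyldimethylsilyl)oxy]-2-[1-(2-iodoethyl)-6-methyl-2-oxo-3-(propan-2-yl)cyclohexyl]-3-methyl-2H-chromene | CC1=C(O[Si](C)(C)C(C)(C)C)c2c(OCc3ccccc3)cc(OCc3ccccc3)cc2O[C@@H]1[C@@]1(CCI)C(=O)[C@H](C(C)C)CC[C@H]1C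
F4 | step 8 | methallyl carbinol, 9'-(2-methylprop-2-enyl)-9'-ol analogue of 12 | CC(=C)C[C@@]1(O)c2c(OCc3ccccc3)cc(OCc3ccccc3)cc2O[C@H]2[C@]1(C)CC[C@@]21C=C(C(C)C)CC[C@H]1C
F5 | step 9 | secondary benzylic alcohol, 9'-ol from reduction of 11 | O[C@@H]1c2c(OCc3ccccc3)cc(OCc3ccccc3)cc2O[C@H]2[C@]1(C)CC[C@@]21C=C(C(C)C)CC[C@H]1C
F6 | step 9 | methallyl chromane, 9'-(2-methylprop-2-enyl) analogue of 14 | CC(=C)C[C@@H]1c2c(OCc3ccccc3)cc(OCc3ccccc3)cc2O[C@H]2[C@]1(C)CC[C@@]21C=C(C(C)C)CC[C@H]1C
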